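Remark on the chemistry (assumption): the target is taken exactly as drawn, with a methyl group on each fusion carbon. Its locants C1–C10 (decalin), C12 (oxymethylene carbon on C9) and C13 (methylene carbon on C8) are kept for every intermediate. The structures of the key-step precursor 18 and product 19 were checked atom by atom against the target and agree with it in constitution and configuration.

## Structural features

The target is a 7-O-alkylated umbelliferone whose C12H2 group hangs on C9 of a cis-fused decalin; rings A and B share the C5–C10 bond and both fusion carbons are quaternary and methylated. Ring A carries the C3 acetate and the C4 gem-dimethyl carbon, so C4, C5 and C10 form a run of three contiguous fully substituted carbons; ring B carries the exocyclic C8 methylene next to the C9 methine. The stereocentres are C3 (S), C5 (S), C10 (R) and C9 (S); C5, C10 and C9 are contiguous, C3 is 1,3 to C5, and the acetoxy group, both angular methyls and C12 all lie on one face. Fragile groups are the acetate (hydride, ylide, acetylide), the coumarin lactone (nucleophiles), the 1,1-disubstituted alkene (acid-induced migration into the ring) and, at the aldehyde stage, the C9–H, which is both α to the carbonyl and allylic. The real difficulties are the congested C4–C5–C10 array with cis methyls, and C9: with C12 cis to both angular methyls, either chair of the cis-decalin pays a syn-axial contact, so this is the less stable C9 epimer and cannot be reached by equilibration. The key step exploits the unit C8(=C13H2)–C9H–C12: a 1,1-disubstituted alkene carbon bonded to a carbonyl α-carbon is what an enol carbon (C9) gives on adding to the internal carbon (C8) of a terminal alkyne. Ring B can therefore be closed last, at C8–C9, from a ring A that carries a butynyl arm on C5 and an enol ether arm on C10.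

## Logic of the disconnections

23 is cut at the C12–O aryl ether bond into 21 and 22. This is the only bond between the two halves, 22 is commercial, and joining last keeps the lactone away from every basic or reducing step. The forward step must etherify a β-branched primary alcohol under neutral conditions.

21 is traced to 19 through 20, by cutting the C9–H bond and the C12–H bond. Because the wanted C9 configuration is the less stable one, the C9–H bond is made the last event at this centre, by kinetic protonation, with reduction in the same flask. The gain is that ring closure no longer has to control C9. The demand is α- rather than γ-protonation, from the face away from the C5 methyl, and reduction faster than epimerization.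

19 is cut at C8–C9 to 18 (key step). The cut removes ring B and leaves a monocyclic ring A with two arms. The forward step must close 6-exo-dig rather than 7-endo, must form the C–C bond before the silyl enol ether is lost, and must not move the new alkene.

18 goes back to 17 (O–Si bond), 17 to 16 (aldehyde masked as methyl enol ether) and 16 to 15 (acetate C–O bond). The acetate is placed only after all hydride, ylide and acetylide chemistry. The demands are enolization of the aldehyde only and an enol ether hydrolysis mild enough for acetate and alkyne. No extra bias at C9 is built into 18, because no spectator change would steer the C9 outcome reliably; that point is settled downstream.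

15 is cut at C7–C8 to 14 and then 13. An acetylide meets a primary, non-neopentyl electrophile. The demand is selective activation of the primary hydroxyl beside the hindered C3 hydroxyl.

13 is cut at C9=C12 to 12 and then 11. Olefination of the lactol adds C12 and at the same time frees the C7 hydroxyl, so the two arms are told apart without protecting groups. The demand is olefination of a neopentyl aldehyde that is present only in equilibrium with its lactol.

11 is reconnected between C9 and C7 (through 10) to 9. Both arms then come from one cyclopentene ring and are cis on C5 and C10 by construction; cleavage of a silyl enol ether leaves the two termini at different oxidation levels. The demand is that ozone meets no other alkene.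

9 goes back to 8 by the C3–H bond. The carbinol is made from the ketone left by the annulation, under reagent control because the substrate bias cannot be predicted. The demand is hydride delivery to one face of a ketone between a quaternary carbon and a CH2, with the enol ether untouched.

8 is cut at C4–CH3 (through 7) to 6, and 6 at the O–Si bond on C9 to 5. The silyl enol ether at C3–C4 releases the enolate regiospecifically; the second enol ether masks the other carbonyl and prepares the ring opening. The demands are cleavage of one of two silyl enol ethers and C- over O-methylation at a doubly neopentyl carbon.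

5 is cut at C5–CH3 to 4. Conjugate addition makes quaternary C5 cis to the C10 methyl and traps the enolate needed above. The demand is 1,4-addition to a tetrasubstituted enone.

4 is cut at C4=C5 to 3, and 3 at C10–C1 to 1 and 2. This is an annulation of two commercial compounds in which an amino acid sets C10, the source of all absolute configuration.

## Other disconnections considered

Alternative 1: The cut is C5–C6 in ring B, by a retro-[3,3] shift that restores a C3–C8 bond. In the forward direction KH with 18-crown-6 turns vinyl carbinol A1 into its alkoxide, whose anionic oxy-Cope shift would give the cis-decalin epoxy ketone A2 as its C8 enolate.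
- In its favour: ring B and the cis relation of the two methylated fusion carbons would arise in one stereospecific pericyclic step enforced by the bicyclo[2.2.2]octene. Both quaternary carbons come from an aromatic ring, so no C–C bond has to be made at a hindered carbon; on this structural point it is better than the chosen plan, whose step 3 is a difficult conjugate addition. The C8 carbonyl and the C12 oxygen are already in place.
- Against it here: A2 lacks the second C4 methyl and the C3 carbinol, so a regioselective C4 methylation (C2 competes) and a C3 reduction remain. The spiro-epoxide must be opened reductively at C9, which then sits α to the C8 ketone. That ketone must be methylenated next to this epimerizable centre. The dearomatization and cycloaddition entry to A1 gives no absolute control without an added resolution or auxiliary, whereas the chosen plan takes it from a catalytic step at the start.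
- Comparison: on mechanism the concerted shift is at least as dependable as the gold closure. On C9 the two plans are equal, since both end with a kinetic protonation next to a carbonyl. On step economy the alternative reaches the bicycle sooner but has the longer and less certain end game.

Alternative 2: The cut is C4–C5. In the forward direction MeAlCl2 opens the (R)-epoxide of phenol A3 at its tertiary carbon and the para carbon, ipso to methyl, attacks to give the dienone carbinol A4.
- In its favour: one step would close ring A and create the gem-dimethyl carbon, quaternary C5 and the C3 carbinol together, with absolute configuration from a simple epoxide. For the C4/C5 array this is better than steps 3 and 5 of the chosen plan.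
- Against it here: C3 emerges epimeric and needs oxidation and stereoselective reduction, the same problem as step 6 (equal). The C10 methyl is still missing; it would have to add to the fully substituted β-carbon of the dienone in competition with the unhindered C6=C7 arm, and cis to the C5 methyl, which is harder than step 3. Ortho attack and dienone–phenol rearrangement threaten under the Lewis acid. Saturation of C6–C7, C8 methylenation and C9 protonation would follow.
- Comparison: shorter and more convergent at the front, but the second quaternary centre and C9 are left to a less controlled back end; overall step count would be similar.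

Alternative 3: The cut is C3–C4. In the forward direction Fe(acac)3 with PhSiH3 transfers a hydrogen atom to the isopropenyl group of aldehyde A5, and the tertiary C4 radical adds to the C3 aldehyde to give carbinol A6.
- In its favour: the gem-dimethyl carbon and the C3–O bond would form in one neutral step, directly at the alcohol level; this is better than the separate reduction of step 6. A radical tolerates the congestion at C4. No noble metal is needed.
- Against it here: the vicinal quaternary carbons C5 and C10 and the C9 centre must already be assembled in A5, so the hardest problem is moved, not solved. Radical addition to a carbonyl is reversible, and the C3 configuration would rest on a chair preference that is as uncertain as in the chosen plan (equal). After A6, ketal removal, methylenation next to an epimerizable C9, ether cleavage, acetylation and etherification remain, against two steps in the chosen plan.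
- Comparison: both plans close a six-membered ring by carbon attack on a π-bond and leave one centre to conformational control; the alternative has the longer end game and the harder precursor.

Key step: step 15

## Steps

Step 1
Reactants: 1 2-methylcyclopentane-1,3-dione; 2 ethyl vinyl ketone (pent-1-en-3-one)
Product: 3 2-methyl-2-(3-oxopentyl)cyclopentane-1,3-dione
Conditions: AcOH (cat.), H2O, 70 °C
Reagents that add atoms: none
Why: Michael addition of the enolized 1,3-dione to the vinyl ketone forms C10–C1; the product has no hydrogen left between the ring carbonyls, so the addition stops, and no stereocentre exists yet because the two ring carbonyls are enantiotopic.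

Step 2
Reactants: 3 2-methyl-2-(3-oxopentyl)cyclopentane-1,3-dione
Product: 4 (7aS)-4,7a-dimethyl-2,3,7,7a-tetrahydro-1H-indene-1,5(6H)-dione
Conditions: L-phenylalanine (1 equiv), (+)-camphor-10-sulfonic acid (0.5 equiv), DMF, 30 to 70 °C
Reagents that add atoms: none
Why: Hajos–Parrish-type intramolecular aldol condensation through the enamine of the side-chain ketone forms C4=C5; a primary amino acid is used because the ethyl ketone is too hindered for a proline enamine, and the L-catalyst should select the ring carbonyl that gives the (S)-enone (C10 set), which can be enriched by crystallization.

Step 3
Reactants: 4 (7aS)-4,7a-dimethyl-2,3,7,7a-tetrahydro-1H-indene-1,5(6H)-dione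
Product: 5 (3aR,7aS)-3a,4,7a-trimethyl-5-(trimethylsilyloxy)-2,3,3a,6,7,7a-hexahydro-1H-inden-1-one (cis-fused; C5 and C10 methyls on one face)
Conditions: Me2CuLi (from CuI and 2 MeLi), Me3SiCl, THF/Et2O, −78 to −20 °C; Et3N, pentane work-up
Reagents that add atoms: lithium dimethylcuprate [Li+].C[Cu-]C; chlorotrimethylsilane C[Si](C)(C)Cl
Why: Cuprate conjugate addition accelerated by Me3SiCl, which traps the enolate as the C3–C4 silyl enol ether and leaves the neopentyl cyclopentanone alone at low temperature; methyl should arrive at C5 on the face of the C10 methyl because only that trajectory leads to the unstrained cis-hydrindane, as is usual for angularly substituted bicyclic enones.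

Step 4
Reactants: 5 (3aR,7aS)-3a,4,7a-trimethyl-5-(trimethylsilyloxy)-2,3,3a,6,7,7a-hexahydro-1H-inden-1-one
Product: 6 bis(silyl enol ether) of the cis-hydrindanedione: Me3Si enol ether at C3–C4 and t-BuMe2Si enol ether at C9–C7
Conditions: LiN(i-Pr)2, THF, −78 °C; t-BuMe2SiCl, DMPU, −78 to 0 °C
Reagents that add atoms: tert-butylchlorodimethylsilane CC(C)(C)[Si](C)(C)Cl
Why: Only C7 carries hydrogens α to the cyclopentanone, so kinetic enolization and O-silylation give one enol ether; it protects this carbonyl through steps 5 and 6 and is the handle for ring opening in step 7, while the Me3Si enol ether is inert to the amide base.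

Step 5
Reactants: 6 bis(silyl enol ether)
Product: 8 cis-hydrindane C3 ketone with C4 gem-dimethyl and the t-BuMe2Si enol ether at C9–C7, via lithium enolate 7 (not isolated)
Conditions: MeLi (1.05 equiv), THF, 0 °C to rt; then MeI, DMPU, −78 to 0 °C
Reagents that add atoms: iodomethane CI
Why: MeLi attacks silicon of the small Me3Si enol ether far faster than the t-BuMe2Si one and releases the C3–C4 lithium enolate regiospecifically; C-methylation by the smallest electrophile completes the gem-dimethyl carbon (regiospecific enolate generation and alkylation), and no stereocentre is formed.

Step 6
Reactants: 8 cis-hydrindane C3 ketone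
Product: 9 (3S)-alcohol: cis-hydrindane with C3 hydroxyl on the face of the two angular methyls and the t-BuMe2Si enol ether at C9–C7
Conditions: (R)-Me-CBS oxazaborolidine (C18H20BNO, 0.5 equiv), catecholborane, toluene, −78 to −30 °C; aq NaOH work-up
Reagents that add atoms: none
Why: Corey–Bakshi–Shibata reduction; the ketone lies between quaternary C4 (large) and C2H2 (small), and with this ranking the (R)-catalyst should deliver hydride to the face that gives the (3S)-carbinol, while catecholborane at low temperature does not hydroborate the silyl enol ether.

Step 7
Reactants: 9 (3S)-alcohol
Product: 11 cis-fused hydroxy δ-lactone (C9 carbonyl on C10; ring O–C7H2–C6H2 on C5; 3S hydroxyl), via hydroxy acid 10 (not isolated)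
Conditions: O3, CH2Cl2/MeOH, −78 °C; NaBH4, −78 °C to rt; aq HCl, then TsOH (cat.), CH2Cl2, rt
Reagents that add atoms: ozone [O-][O+]=O
Why: Ozonolysis of the silyl enol ether cleaves C9=C7 to a carboxylic acid at C9 and, after borohydride reduction, a primary alcohol at C7; on acidification the δ-hydroxy acid closes to the six-membered lactone, which tells the two arms apart by oxidation level, and no stereocentre is touched.

Step 8
Reactants: 11 hydroxy δ-lactone
Product: 12 lactol (C9 hemiacetal; anomers)
Conditions: i-Bu2AlH (2.5 equiv), CH2Cl2, −78 °C; aq potassium sodium tartrate
Reagents that add atoms: none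
Why: Partial reduction of a lactone; the aluminium hemiacetal of the neopentyl carbonyl persists at −78 °C, so reduction stops at the lactol, and the extra equivalent allows for the free C3 hydroxyl.

Step 9
Reactants: 12 lactol
Product: 13 ring A diol with (2-methoxyvinyl) on C10 (E/Z) and 2-hydroxyethyl on C5
Conditions: Ph3P(CH2OMe)Cl, KN(SiMe3)2, THF, 0 to 40 °C
Reagents that add atoms: (methoxymethyl)triphenylphosphonium chloride COC[P+](c1ccccc1)(c1ccccc1)c1ccccc1.[Cl-]
Why: Wittig olefination of the ring-opened hydroxy aldehyde with a small, reactive ylide adds C12 as an enol ether and frees the C7 hydroxyl in the same event; excess ylide covers the two alkoxides, and both alkene isomers are used.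

Step 10
Reactants: 13 ring A diol
Product: 14 primary C7 p-toluenesulfonate
Conditions: TsCl (1.1 equiv), pyridine, CH2Cl2, 0 °C
Reagents that add atoms: p-toluenesulfonyl chloride Cc1ccc(cc1)S(Cl)(=O)=O
Why: Sulfonylation is selective for the unhindered primary alcohol over the C3 hydroxyl, which is secondary and flanked by the gem-dimethyl carbon; basic conditions spare the enol ether.

Step 11
Reactants: 14 primary C7 p-toluenesulfonate
Product: 15 ring A alcohol with but-3-ynyl on C5 and (2-methoxyvinyl) on C10
Conditions: LiC≡CH·H2NCH2CH2NH2 (4 equiv), DMSO, rt
Reagents that add atoms: lithium acetylide ethylenediamine complex [Li+].[C-]#C.NCCN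
Why: SN2 displacement of a primary sulfonate by acetylide in a dipolar aprotic solvent adds C8 and C13 as the terminal alkyne; C7 is not neopentyl, and the C3 alkoxide is a spectator that cannot reach C7 from the opposite face of ring A.

Step 12
Reactants: 15 ring A alkynyl alcohol
Product: 16 C3 acetate
Conditions: Ac2O, DMAP (cat.), pyridine, rt to 40 °C
Reagents that add atoms: acetic anhydride CC(=O)OC(C)=O
Why: DMAP-catalysed acylation of the hindered secondary alcohol; it is placed here because every hydride, ylide and acetylide step is now past.

Step 13
Reactants: 16 C3 acetate
Product: 17 aldehyde: ring A acetate with but-3-ynyl on C5 and 2-oxoethyl on C10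
Conditions: 1 M HCl, THF, rt
Reagents that add atoms: water O
Why: Acid hydrolysis of the enol ether by protonation at C9 and collapse of the hemiacetal; acetate and terminal alkyne tolerate dilute acid at room temperature.

Step 14
Reactants: 17 aldehyde
Product: 18 ring A alkynyl silyl enol ether: acetate with but-3-ynyl on C5 and (E)-2-(tert-butyldimethylsilyloxy)vinyl on C10
Conditions: t-BuMe2SiOTf, Et3N, CH2Cl2, −78 to 0 °C
Reagents that add atoms: tert-butyldimethylsilyl trifluoromethanesulfonate CC(C)(C)[Si](C)(C)OS(=O)(=O)C(F)(F)F
Why: Soft enolization: O-silylation of the aldehyde and deprotonation at C9 by the amine, far easier than enolization of the acetate; the E geometry is expected because the tertiary C10 avoids the siloxy group, and the geometry is lost again in step 15.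

Step 15
Reactants: 18 ring A alkynyl silyl enol ether
Product: 19 (3S,5S,9S,10R)-C12 aldehyde with exocyclic C8 methylene (cis-decalin)
Conditions: Ph3PAuCl (5 mol%), AgOTf (5 mol%), toluene/MeOH (10:1), rt
Reagents that add atoms: none
Why: Ph3PAu+ (monovalent gold, freed from Ph3PAuCl by AgOTf) binds the terminal alkyne and the enol ether carbon C9 adds anti to gold at the internal carbon C8, giving a vinyl gold species and a silyloxocarbenium ion at C12; methanol takes the silyl group to reveal the aldehyde and protonates the C–Au bond with retention, so the C8=C13 alkene is delivered without migration. The closest known reaction type is the gold-catalysed exo-dig carbocyclization of silyl enol ethers onto tethered terminal alkynes, a catalytic Conia-ene variant. Ring B closes in the 6-exo-dig mode, since the 7-endo path would need attack at the unsubstituted terminus C13 against the Markovnikov polarization of the gold–alkyne complex. The closure is helped by the adjacent quaternary carbons C5 and C10, which hold the two arms gauche on one face of ring A. C9 is the one new stereocentre and is fixed in the C–C bond-forming event by a chair-like array with C12 pseudo-equatorial; the drawn (9S) configuration follows when ring A takes the chair with the C10 arm axial, the opposite one when ring A takes its other chair. These two arrays lie close in energy, so the route asks no facial selectivity at C9 of this step: C9 becomes planar again in dienolate 20 and is set for good in step 16. The step does need exo over endo closure (secured by the terminal alkyne), C–C bond formation ahead of protodesilylation (secured by the bulky silyl group and the low methanol content) and an untouched acetate (neutral conditions).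

Step 16
Reactants: 19 (3S,5S,9S,10R)-C12 aldehyde with exocyclic C8 methylene
Product: 21 (3S,5S,9S,10R)-C12 primary alcohol with C3 acetate and C8 methylene, via potassium dienolate 20 (not isolated)
Conditions: KN(SiMe3)2 (1.2 equiv), THF, −78 to −40 °C; AcOH, −78 °C; then NaBH4, MeOH, −78 to −20 °C
Reagents that add atoms: none
Why: Deconjugative kinetic protonation of a dienolate followed by borohydride reduction: C9 is planar in 20, so the outcome does not depend on the C9 configuration with which the aldehyde leaves step 15, and protonation occurs at the α-carbon C9, which keeps the exocyclic methylene. The proton should arrive on the outward α lobe, because in the favoured chair, with the C10 methyl equatorial on ring B, the β lobe lies under the axial C5 methyl; the resulting less stable (9S)-aldehyde is reduced in the same flask before it can epimerize.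

Step 17
Reactants: 21 (3S,5S,9S,10R)-C12 primary alcohol; 22 umbelliferone (7-hydroxycoumarin)
Product: 23 target
Conditions: PPh3, DIAD, THF, 0 °C to rt
Reagents that add atoms: none
Why: Mitsunobu etherification of an acidic phenol with a primary alcohol; C12 is not stereogenic, and the neutral conditions spare the acetate, the lactone and the exocyclic alkene.

## Compound list

1 | 2-methylcyclopentane-1,3-dione | CC1C(=O)CCC1=O | starting material
2 | ethyl vinyl ketone | CCC(=O)C=C | starting material
3 | 2-methyl-2-(3-oxopentyl)cyclopentane-1,3-dione | CCC(=O)CCC1(C)C(=O)CCC1=O | intermediate
4 | (7aS)-4,7a-dimethyl-2,3,7,7a-tetrahydro-1H-indene-1,5(6H)-dione | CC1=C2CCC(=O)[C@@]2(C)CCC1=O | intermediate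
5 | (3aR,7aS)-3a,4,7a-trimethyl-5-(trimethylsilyloxy)-2,3,3a,6,7,7a-hexahydro-1H-inden-1-one | C[Si](C)(C)OC1=C(C)[C@@]2(C)CCC(=O)[C@@]2(C)CC1 | intermediate
6 | bis(silyl enol ether) of the cis-hydrindanedione | C[Si](C)(C)OC1=C(C)[C@@]2(C)CC=C(O[Si](C)(C)C(C)(C)C)[C@@]2(C)CC1 | intermediate
7 | lithium enolate (C3–C4) | [Li+].[O-]C1=C(C)[C@@]2(C)CC=C(O[Si](C)(C)C(C)(C)C)[C@@]2(C)CC1 | intermediate (not isolated)
8 | cis-hydrindane C3 ketone with C4 gem-dimethyl and silyl enol ether | O=C1C(C)(C)[C@@]2(C)CC=C(O[Si](C)(C)C(C)(C)C)[C@@]2(C)CC1 | intermediate
9 | (3S)-alcohol with silyl enol ether | O[C@@H]1C(C)(C)[C@@]2(C)CC=C(O[Si](C)(C)C(C)(C)C)[C@@]2(C)CC1 | intermediate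
10 | hydroxy acid (C9 acid on C10, 2-hydroxyethyl on C5) | O[C@@H]1C(C)(C)[C@@](C)(CCO)[C@@](C)(C(=O)O)CC1 | intermediate (not isolated)
11 | cis-fused hydroxy δ-lactone | O[C@@H]1C(C)(C)[C@@]2(C)CCOC(=O)[C@@]2(C)CC1 | intermediate
12 | lactol | O[C@@H]1C(C)(C)[C@@]2(C)CCOC(O)[C@@]2(C)CC1 | intermediate
13 | diol with (2-methoxyvinyl) arm (E/Z) | O[C@@H]1C(C)(C)[C@@](C)(CCO)[C@@](C)(C=COC)CC1 | intermediate
14 | primary C7 p-toluenesulfonate | O[C@@H]1C(C)(C)[C@@](C)(CCOS(=O)(=O)c2ccc(C)cc2)[C@@](C)(C=COC)CC1 | intermediate
15 | alkynyl alcohol with (2-methoxyvinyl) arm | O[C@@H]1C(C)(C)[C@@](C)(CCC#C)[C@@](C)(C=COC)CC1 | intermediate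
16 | C3 acetate of 15 | CC(=O)O[C@@H]1C(C)(C)[C@@](C)(CCC#C)[C@@](C)(C=COC)CC1 | intermediate
17 | alkynyl aldehyde (2-oxoethyl on C10) | CC(=O)O[C@@H]1C(C)(C)[C@@](C)(CCC#C)[C@@](C)(CC=O)CC1 | intermediate
18 | ring A alkynyl silyl enol ether (key-step precursor) | C#CCC[C@]1(C)C(C)(C)[C@@H](OC(C)=O)CC[C@]1(C)/C=C/O[Si](C)(C)C(C)(C)C | intermediate
19 | (3S,5S,9S,10R)-C12 aldehyde with exocyclic methylene (key-step product) | C=C1CC[C@]2(C)C(C)(C)[C@@H](OC(C)=O)CC[C@]2(C)[C@H]1C=O | intermediate
20 | potassium dienolate (O–C12=C9–C8=C13) | C=C1CC[C@]2(C)C(C)(C)[C@@H](OC(C)=O)CC[C@]2(C)C1=C[O-].[K+] | intermediate (not isolated)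
21 | (3S,5S,9S,10R)-C12 primary alcohol | C=C1CC[C@]2(C)C(C)(C)[C@@H](OC(C)=O)CC[C@]2(C)[C@H]1CO | intermediate
22 | umbelliferone | O=c1ccc2ccc(O)cc2o1 | starting material
23 | target | C=C1CC[C@]2(C)C(C)(C)[C@@H](OC(C)=O)CC[C@]2(C)[C@H]1COc1ccc2ccc(=O)oc2c1 | target

## Step count and least certain steps

Total: 17 steps. Longest linear sequence: 17 steps (1 and 2 to 23; 22 enters in the last step).

Step 15 (key step). Protodesilylation of the enol ether by methanol and adventitious acid may outrun C–C bond formation and return 17, because C9 is a neopentyl nucleophile; the second weakness, no facial control at C9, is already absorbed by step 16. Fallback: setting out from 18, stoichiometric activation of the alkyne by divalent mercury (HgCl2, (Me3Si)2NH, CH2Cl2) closes the same C8–C9 bond to the vinylmercuric chloride F1, and NaI with aqueous HCl then replaces mercury by hydrogen with retention; the route is rejoined at 19.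

Step 3. Methyl transfer to the fully substituted β-carbon may not take place (recovered or reduced enone), because C5 is flanked by quaternary C10 and the α-carbon is methylated. Fallback: setting out from 4, NaBH4 with CeCl3·7H2O reduces both carbonyls to the diol F2, whose allylic C3 hydroxyl on the face of the C10 methyl directs Et2Zn/CH2I2 cyclopropanation of C4=C5 to that face to give the cyclopropyl diol F3. Dess–Martin oxidation gives the cyclopropyl dione F4. Me3SiI opens the conjugated cyclopropane at its CH2 carbon to the iodomethyl silyl enol ether F5, and Bu3SnH with AIBN removes iodine; the route is rejoined at 5.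

Step 5. O-methylation, or proton transfer followed by methylation at C2, may compete, because the enolate carbon is tetrasubstituted and next to a quaternary centre. Fallback: setting out from 5, Et2Zn/CH2I2 cyclopropanates the silyl enol ether to the siloxycyclopropane F6, and NaOH in MeOH opens it toward the primary carbon to the gem-dimethyl dione F7. The more reactive cyclohexanone is reduced under the conditions of step 6 to the hydroxy ketone F8. LiN(i-Pr)2 (2 equiv) with t-BuMe2SiCl (1 equiv) then silylates the enolate oxygen; the route is rejoined at 9.

Step 6. The substrate bias may override the catalyst, or the neopentyl ketone may react too slowly, because the two chairs of ring A expose opposite faces of C3. Fallback: setting out from 8, control is handed to the substrate with an achiral hydride chosen by trajectory (NaBH4 for axial, LiBH(s-Bu)3 for equatorial delivery). The (3R)-alcohol F9 is separated and returned to 8 by Dess–Martin oxidation; the (3S)-alcohol rejoins the route at 9.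

Step 9. Olefination may stall, because the lactol opens only to a small extent and its aldehyde sits on a carbon flanked by two quaternary centres. Fallback: setting out from 12, the lithium reagent from Me3SiCH2OMe and s-BuLi adds irreversibly to the open form to give the β-hydroxysilane F10, and KH induces Peterson elimination; the route is rejoined at 13.

Step 16. Protonation from the β face or at C13, incomplete enolization, or addition of the amide to the aldehyde carbonyl would erode C9 or divert material, because the bulky base must reach a hindered C–H. Fallback: setting out from 19, soft enolization (t-BuMe2SiOTf, Et3N) gives the silyl dienol ether F11 without strong base. Bu4NF with AcOH at −78 °C then releases and protonates the dienolate, and NaBH4 is added to the same flask; the route is rejoined at 21.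

## Further compounds

F1 | step 15 | vinylmercuric chloride of the cyclized aldehyde | Cl[Hg]C=C1CC[C@]2(C)C(C)(C)[C@@H](OC(C)=O)CC[C@]2(C)C1C=O
F2 | step 3 | hydrindene diol (allylic C3 hydroxyl and C9 hydroxyl, both on the face of the C10 methyl) | CC1=C2CC[C@H](O)[C@@]2(C)CC[C@@H]1O
F3 | step 3 | cyclopropyl diol (CH2 across C4–C5 on the face of the C10 methyl) | C[C@@]12C[C@@]13CC[C@H](O)[C@@]3(C)CC[C@@H]2O
F4 | step 3 | cyclopropyl dione | C[C@@]12C[C@@]13CCC(=O)[C@@]3(C)CCC2=O
F5 | step 3 | iodomethyl silyl enol ether (C5–CH2I) | C[Si](C)(C)OC1=C(C)[C@@]2(CI)CCC(=O)[C@@]2(C)CC1
F6 | step 5 | siloxycyclopropane from 5 | C[Si](C)(C)OC12CC1(C)[C@@]3(C)CCC(=O)[C@@]3(C)CC2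
F7 | step 5 | cis-3a,4,4,7a-tetramethylhexahydroindane-1,5-dione | O=C1C(C)(C)[C@@]2(C)CCC(=O)[C@@]2(C)CC1
F8 | step 5 | (3S)-hydroxy ketone | O[C@@H]1C(C)(C)[C@@]2(C)CCC(=O)[C@@]2(C)CC1
F9 | step 6 | (3R)-epimer of 9 | O[C@H]1C(C)(C)[C@@]2(C)CC=C(O[Si](C)(C)C(C)(C)C)[C@@]2(C)CC1
F10 | step 9 | β-hydroxysilane adduct (triol) | O[C@@H]1C(C)(C)[C@@](C)(CCO)[C@@](C)(C(O)C(OC)[Si](C)(C)C)CC1
F11 | step 16 | silyl dienol ether of 19 | C=C1CC[C@]2(C)C(C)(C)[C@@H](OC(C)=O)CC[C@]2(C)C1=CO[Si](C)(C)C(C)(C)C
A1 | alternative 1 | vinyl bicyclo[2.2.2]octenol with spiro-epoxide (oxy-Cope substrate) | C=C[C@]1(O)[C@]2(CO2)[C@@]3(C)CC[C@]1(OC)C(C)=C3C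
A2 | alternative 1 | cis-decalin epoxy ketone with C3 enol ether | O=C1CC[C@]2(C)C(C)=C(OC)CC[C@]2(C)[C@@]13CO3
A3 | alternative 2 | 2-[(tert-butyldimethylsilyloxy)methyl]-3-[2-((2R)-3,3-dimethyloxiran-2-yl)ethyl]-4-methylphenol | Cc1ccc(O)c(CO[Si](C)(C)C(C)(C)C)c1CC[C@H]1OC1(C)C
A4 | alternative 2 | bicyclic dienone carbinol (3-epi) | O=C1C=C[C@]2(C)C(C)(C)[C@H](O)CCC2=C1CO[Si](C)(C)C(C)(C)C
A5 | alternative 3 | ring B ketal aldehyde with isopropenyl on C5 and 3-oxopropyl on C10 | C12(CC[C@](C)(C(C)=C)[C@](C)(CCC=O)[C@H]1COCc1ccc(OC)cc1)OCCO2
A6 | alternative 3 | cis-decalin C3 carbinol | C12(CC[C@]3(C)C(C)(C)[C@@H](O)CC[C@]3(C)[C@H]1COCc1ccc(OC)cc1)OCCO2
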